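**Retrosynthetic overview**

- The only carbocycle, the cyclohexane C1–C6, is closed first by forming the C1–C6 bond in an intramolecular carbonyl-ene reaction of an acyclic farnesane aldehyde, which copies the farnesyl-to-bisabolane ring closure; the oxirane is added second by hydroxyl-directed epoxidation.
- Enabling feature: ring carbon C6 carries the C7=C14 methylene next to carbinol carbon C1 (homoallylic alcohol O–C1–C6–C7=C14, the ene retron), and the ring C3–C4 unit can serve as a Z-alkene turn in the open chain.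
- The ene closure should give the all-equatorial ring with the C1 hydroxyl trans to its neighbours; C1 is then corrected by oxidation and bulky-hydride reduction, after which the cis-diol directs the epoxidation and is esterified twice.
- The acyclic aldehyde comes from two Z-selective Wittig olefinations (C3=C4 and C6=C7) that join two α-oxygenated methyl ketones through a three-carbon bis-phosphonium linchpin (C4–C6).
- Stereochemical sources: C2 from (R)-glycerate, C8 from proline-catalysed α-oxygenation of sulcatone, C6 from the key step, C1 from the reduction, C3 and C4 from the directed epoxidation.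

Key step: step 10

Remark: bisabolane numbering is used (ring C1–C6; C7 bears the C14 methylene and C8; C15 is the methyl on C3), and β is the ring face that carries the C6 side chain.

**Route**

Step 1
Reactants: 1 6-methylhept-5-en-2-one (sulcatone)
Product: 3 (3S)-3-hydroxy-6-methylhept-5-en-2-one, via α-anilinooxy ketone 2 (not isolated)
Conditions: PhNO (slow addition), 1 (3 equiv), D-proline (20 mol%), DMF, 0 °C; then CuSO4·5H2O (30 mol%), MeOH, 0 °C
Reagents that add atoms: nitrosobenzene, O=Nc1ccccc1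
Why: Proline-catalysed α-aminoxylation (O-selective nitroso aldol) should proceed through the more substituted enamine at C8, with the carboxylic acid-directed approach of PhNO setting C8 as S (D-proline, mirror image of the R products known with L-proline), and copper-mediated N–O cleavage then frees the hydroxyl group.

Step 2
Reactants: 3 (3S)-3-hydroxy-6-methylhept-5-en-2-one
Product: 4 (3S)-3-(tert-butyldimethylsilyloxy)-6-methylhept-5-en-2-one
Conditions: TBSCl, imidazole, DMF, 0 °C → rt
Reagents that add atoms: tert-butyl(chloro)dimethylsilane, CC(C)(C)[Si](C)(C)Cl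
Why: Standard silylation of a secondary alcohol under mild conditions that should not enolise the α-oxygenated ketone, so C8 is kept.

Step 3
Reactants: 5 methyl (4R)-2,2-dimethyl-1,3-dioxolane-4-carboxylate
Product: 6 (4R)-N-methoxy-N,2,2-trimethyl-1,3-dioxolane-4-carboxamide
Conditions: MeNH(OMe)·HCl, i-PrMgCl, THF, −20 °C
Reagents that add atoms: N,O-dimethylhydroxylamine hydrochloride, Cl.CNOC
Why: Direct ester-to-Weinreb-amide conversion with the magnesium amide is fast at low temperature and is known to leave α-alkoxy stereocentres intact.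

Step 4
Reactants: 6 (4R)-N-methoxy-N,2,2-trimethyl-1,3-dioxolane-4-carboxamide
Product: 7 1-[(4R)-2,2-dimethyl-1,3-dioxolan-4-yl]ethan-1-one
Conditions: MeMgBr, THF, −78 → 0 °C
Reagents that add atoms: methylmagnesium bromide, C[Mg]Br
Why: Grignard addition to a Weinreb amide stops at the chelated tetrahedral intermediate and gives the methyl ketone (C3 with C15) without over-addition.

Step 5
Reactants: 7 1-[(4R)-2,2-dimethyl-1,3-dioxolan-4-yl]ethan-1-one; 8 propane-1,3-diylbis(triphenylphosphonium) dibromide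
Product: 10 {(3Z)-4-[(4S)-2,2-dimethyl-1,3-dioxolan-4-yl]pent-3-en-1-yl}triphenylphosphonium bromide, via mono-ylide 9 (not isolated)
Conditions: 8 (2 equiv), KN(SiMe3)2 (2 equiv), THF, −40 → 0 °C; then 7 (1 equiv), −78 °C → rt
Reagents that add atoms: none
Why: Wittig olefination of an α-alkoxy methyl ketone with a non-stabilised ylide is known to place the alkoxy-bearing carbon cis to the ylide chain (3Z, C2 cis to C5), and the excess of the more acidic bis-salt should act as a proton reservoir that keeps the product salt from being deprotonated and olefinated a second time.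

Step 6
Reactants: 10 {(3Z)-4-[(4S)-2,2-dimethyl-1,3-dioxolan-4-yl]pent-3-en-1-yl}triphenylphosphonium bromide; 4 (3S)-3-(tert-butyldimethylsilyloxy)-6-methylhept-5-en-2-one
Product: 12 (4S)-4-[(2Z,5Z,7S)-7-(tert-butyldimethylsilyloxy)-6,10-dimethylundeca-2,5,9-trien-2-yl]-2,2-dimethyl-1,3-dioxolane, via phosphorus ylide 11 (not isolated)
Conditions: 10 (1.3 equiv), KN(SiMe3)2 (1.25 equiv), THF, −78 °C; then 4, −78 °C → rt
Reagents that add atoms: none
Why: A second Z-selective Wittig olefination of an α-silyloxy methyl ketone should set the 6Z alkene (C8 cis to C5, C14 methyl trans to C5) and complete the skipped Z,Z-diene at low temperature without touching C2 or C8.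

Step 7
Reactants: 12 (4S)-4-[(2Z,5Z,7S)-7-(tert-butyldimethylsilyloxy)-6,10-dimethylundeca-2,5,9-trien-2-yl]-2,2-dimethyl-1,3-dioxolane
Product: 13 (2S,3Z,6Z,8S)-8-(tert-butyldimethylsilyloxy)-3,7,11-trimethyldodeca-3,6,10-triene-1,2-diol
Conditions: CuCl2·2H2O, MeCN, 0 °C → rt
Reagents that add atoms: none
Why: Mild Lewis acid-assisted hydrolysis of a terminal acetonide should spare the secondary silyl ether and avoid ionising the allylic C2–O bond.

Step 8
Reactants: 13 (2S,3Z,6Z,8S)-8-(tert-butyldimethylsilyloxy)-3,7,11-trimethyldodeca-3,6,10-triene-1,2-diol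
Product: 14 (2S,3Z,6Z,8S)-8-(tert-butyldimethylsilyloxy)-3,7,11-trimethyl-1,2-bis(triethylsilyloxy)dodeca-3,6,10-triene
Conditions: Et3SiCl, imidazole, DMAP (cat.), CH2Cl2, 0 °C → rt
Reagents that add atoms: chlorotriethylsilane, CC[Si](Cl)(CC)CC
Why: Exhaustive silylation gives a primary and a secondary triethylsilyl ether that the next step can tell apart, and a non-chelating protecting group at O2 for the key step.

Step 9
Reactants: 14 (2S,3Z,6Z,8S)-8-(tert-butyldimethylsilyloxy)-3,7,11-trimethyl-1,2-bis(triethylsilyloxy)dodeca-3,6,10-triene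
Product: 15 (2S,3Z,6Z,8S)-8-(tert-butyldimethylsilyloxy)-3,7,11-trimethyl-2-(triethylsilyloxy)dodeca-3,6,10-trienal
Conditions: (COCl)2, DMSO, CH2Cl2, −78 → −40 °C; i-Pr2NEt, −78 → −20 °C; crude aldehyde used at once
Reagents that add atoms: none
Why: Swern oxidation is known to convert primary triethylsilyl ethers directly into aldehydes while secondary silyl ethers survive, and the hindered amine at low temperature should avoid epimerisation at C2 and migration of the 3,4-alkene.

Step 10
Reactants: 15 (2S,3Z,6Z,8S)-8-(tert-butyldimethylsilyloxy)-3,7,11-trimethyl-2-(triethylsilyloxy)dodeca-3,6,10-trienal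
Product: 16 (1S,2S,6S)-6-[(3S)-3-(tert-butyldimethylsilyloxy)-6-methylhepta-1,5-dien-2-yl]-3-methyl-2-(triethylsilyloxy)cyclohex-3-en-1-ol (1α-OH; 2β-OSiEt3; 6β side chain)
Conditions: MeAl(OAr)2 (Ar = 4-bromo-2,6-di-tert-butylphenyl; 1.5 equiv, from AlMe3 and 2 ArOH), CH2Cl2, −78 °C; 1 M HCl work-up
Reagents that add atoms: none
Why: The bulky monodentate aluminium phenoxide binds the aldehyde oxygen, C6 of the 6,7-alkene adds to C1 and a C14 hydrogen passes to the carbonyl oxygen in one six-membered ene transition state, so the C1–C6 bond, the C1 carbinol and the C7=C14 methylene arise together. The closest known reaction is the Lewis acid-promoted intramolecular carbonyl-ene cyclisation of citronellal to isopulegol. The cyclohexene closes in a 6-exo-trig mode at the carbonyl carbon (oxygen and C7 stay outside the ring), with the 3Z alkene as the turn that brings C1 and C6 together. C6 is controlled by C2: in the chair-like transition state the C2 silyloxy group should sit pseudoequatorial and antiperiplanar to the forming bond (no chelation by the encapsulated aluminium) with the alkenyl unit equatorial, so C6 forms cis to the C2 oxygen. C1 should form trans to both, because the 6Z geometry puts only the C14 methyl (trans to C5) within reach of the oxygen in the all-equatorial trans-fused array; this centre is not needed, since step 11 erases it. The step needs hydrogen transfer from C14 and not from C8, no reaction at the C3=C4 or C10=C11 alkenes and no free cation: the 6Z geometry secures the first, ring size (three- or ten-membered alternatives) the second, and the concerted pathway under a non-protic aluminium reagent the third.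

Step 11
Reactants: 16 (1S,2S,6S)-6-[(3S)-3-(tert-butyldimethylsilyloxy)-6-methylhepta-1,5-dien-2-yl]-3-methyl-2-(triethylsilyloxy)cyclohex-3-en-1-ol
Product: 17 (2S,6S)-6-[(3S)-3-(tert-butyldimethylsilyloxy)-6-methylhepta-1,5-dien-2-yl]-3-methyl-2-(triethylsilyloxy)cyclohex-3-en-1-one
Conditions: Dess–Martin periodinane, CH2Cl2, 0 °C → rt
Reagents that add atoms: none
Why: Dess–Martin oxidation is near-neutral and should give the ketone without epimerising C2 or C6 or conjugating either β,γ-alkene.

Step 12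
Reactants: 17 (2S,6S)-6-[(3S)-3-(tert-butyldimethylsilyloxy)-6-methylhepta-1,5-dien-2-yl]-3-methyl-2-(triethylsilyloxy)cyclohex-3-en-1-one
Product: 18 (1R,2S,6S)-6-[(3S)-3-(tert-butyldimethylsilyloxy)-6-methylhepta-1,5-dien-2-yl]-3-methyl-2-(triethylsilyloxy)cyclohex-3-en-1-ol (1β-OH; all-cis)
Conditions: LiBH(s-Bu)3 (L-Selectride), THF, −78 °C; aq. NH4Cl
Reagents that add atoms: none
Why: Steric approach control in a bulky trialkylborohydride reduction should deliver hydride to C1 from the α face, away from the two flanking β substituents, giving the axial 1β alcohol cis to both neighbours; a 1,2-silyl shift between O1 and O2 would be harmless because step 13 removes the group.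

Step 13
Reactants: 18 (1R,2S,6S)-6-[(3S)-3-(tert-butyldimethylsilyloxy)-6-methylhepta-1,5-dien-2-yl]-3-methyl-2-(triethylsilyloxy)cyclohex-3-en-1-ol
Product: 19 (1R,2S,6S)-6-[(3S)-3-(tert-butyldimethylsilyloxy)-6-methylhepta-1,5-dien-2-yl]-3-methylcyclohex-3-ene-1,2-diol
Conditions: PPTS (cat.), MeOH, 0 °C
Reagents that add atoms: none
Why: Mild acidic methanolysis removes a triethylsilyl ether much faster than the secondary tert-butyldimethylsilyl ether at C8.

Step 14
Reactants: 19 (1R,2S,6S)-6-[(3S)-3-(tert-butyldimethylsilyloxy)-6-methylhepta-1,5-dien-2-yl]-3-methylcyclohex-3-ene-1,2-diol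
Product: 20 (1R,2R,3R,4S,6S)-4-[(3S)-3-(tert-butyldimethylsilyloxy)-6-methylhepta-1,5-dien-2-yl]-1-methyl-7-oxabicyclo[4.1.0]heptane-2,3-diol (3β,4β-epoxide in bisabolane numbering)
Conditions: VO(acac)2 (5 mol%), t-BuOOH (1.2 equiv), CH2Cl2, 0 °C → rt
Reagents that add atoms: tert-butyl hydroperoxide, CC(C)(C)OO
Why: In this hydroxyl-directed epoxidation the vanadium-bound allylic C2 hydroxyl should deliver oxygen to the β face of C3=C4, setting C3 and C4 cis to the C2 oxygen, while the undirected C10=C11 and the only homoallylic C7=C14 alkenes react far more slowly.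

Step 15
Reactants: 20 (1R,2R,3R,4S,6S)-4-[(3S)-3-(tert-butyldimethylsilyloxy)-6-methylhepta-1,5-dien-2-yl]-1-methyl-7-oxabicyclo[4.1.0]heptane-2,3-diol
Product: 21 (1S,2R,3R,4S,6S)-4-[(3S)-3-(tert-butyldimethylsilyloxy)-6-methylhepta-1,5-dien-2-yl]-1-methyl-7-oxabicyclo[4.1.0]heptane-2,3-diyl bis[(2Z)-2-methylbut-2-enoate]
Conditions: angelic anhydride (4 equiv), LiN(SiMe3)2 (2.4 equiv, added last), THF, −40 → 0 °C
Reagents that add atoms: angelic anhydride, C/C=C(/C)C(=O)OC(=O)/C(C)=C\C
Why: Acylation of lithium alkoxides with angelic anhydride at low temperature is a known way to esterify hindered secondary alcohols without Z-to-E isomerisation, and the cis relation of hydroxyls and oxirane rules out Payne rearrangement.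

Step 16
Reactants: 21 (1S,2R,3R,4S,6S)-4-[(3S)-3-(tert-butyldimethylsilyloxy)-6-methylhepta-1,5-dien-2-yl]-1-methyl-7-oxabicyclo[4.1.0]heptane-2,3-diyl bis[(2Z)-2-methylbut-2-enoate]
Product: 22 (1S,2R,3R,4S,6S)-4-[(3S)-3-hydroxy-6-methylhepta-1,5-dien-2-yl]-1-methyl-7-oxabicyclo[4.1.0]heptane-2,3-diyl bis[(2Z)-2-methylbut-2-enoate]
Conditions: Bu4NF, AcOH (1:1), THF, 0 °C → rt
Reagents that add atoms: none
Why: Fluoride desilylation buffered with acetic acid should free the C8 hydroxyl without ester cleavage, angelate isomerisation or epoxide opening.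

Step 17
Reactants: 22 (1S,2R,3R,4S,6S)-4-[(3S)-3-hydroxy-6-methylhepta-1,5-dien-2-yl]-1-methyl-7-oxabicyclo[4.1.0]heptane-2,3-diyl bis[(2Z)-2-methylbut-2-enoate]
Product: 23 (1S,2R,3R,4S,6S)-4-[(3S)-3-acetoxy-6-methylhepta-1,5-dien-2-yl]-1-methyl-7-oxabicyclo[4.1.0]heptane-2,3-diyl bis[(2Z)-2-methylbut-2-enoate] (target)
Conditions: Ac2O, pyridine, DMAP (cat.), CH2Cl2, 0 °C → rt
Reagents that add atoms: acetic anhydride, CC(=O)OC(C)=O
Why: Standard acetylation of the only free (secondary allylic) hydroxyl group with retention at C8 completes the target.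

**Compound list**

1 | 6-methylhept-5-en-2-one (sulcatone) | CC(=O)CCC=C(C)C | starting material
2 | (3S)-6-methyl-3-[(phenylamino)oxy]hept-5-en-2-one | CC(=O)[C@@H](ONc1ccccc1)CC=C(C)C | intermediate (not isolated)
3 | (3S)-3-hydroxy-6-methylhept-5-en-2-one | CC(=O)[C@@H](O)CC=C(C)C | intermediate
4 | (3S)-3-(tert-butyldimethylsilyloxy)-6-methylhept-5-en-2-one | CC(=O)[C@@H](O[Si](C)(C)C(C)(C)C)CC=C(C)C | intermediate
5 | methyl (4R)-2,2-dimethyl-1,3-dioxolane-4-carboxylate | COC(=O)[C@H]1COC(C)(C)O1 | starting material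
6 | (4R)-N-methoxy-N,2,2-trimethyl-1,3-dioxolane-4-carboxamide | CON(C)C(=O)[C@H]1COC(C)(C)O1 | intermediate
7 | 1-[(4R)-2,2-dimethyl-1,3-dioxolan-4-yl]ethan-1-one | CC(=O)[C@H]1COC(C)(C)O1 | intermediate
8 | propane-1,3-diylbis(triphenylphosphonium) dibromide | [Br-].[Br-].c1ccc(cc1)[P+](c1ccccc1)(c1ccccc1)CCC[P+](c1ccccc1)(c1ccccc1)c1ccccc1 | starting material
9 | triphenyl[3-(triphenylphosphoranylidene)propyl]phosphonium bromide (mono-ylide) | [Br-].c1ccc(cc1)P(c1ccccc1)(c1ccccc1)=CCC[P+](c1ccccc1)(c1ccccc1)c1ccccc1 | intermediate (not isolated)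
10 | {(3Z)-4-[(4S)-2,2-dimethyl-1,3-dioxolan-4-yl]pent-3-en-1-yl}triphenylphosphonium bromide | CC1(C)OC[C@@H](O1)/C(C)=C\CC[P+](c1ccccc1)(c1ccccc1)c1ccccc1.[Br-] | intermediate
11 | {(3Z)-4-[(4S)-2,2-dimethyl-1,3-dioxolan-4-yl]pent-3-en-1-ylidene}triphenylphosphorane | CC1(C)OC[C@@H](O1)/C(C)=C\CC=P(c1ccccc1)(c1ccccc1)c1ccccc1 | intermediate (not isolated)
12 | (4S)-4-[(2Z,5Z,7S)-7-(tert-butyldimethylsilyloxy)-6,10-dimethylundeca-2,5,9-trien-2-yl]-2,2-dimethyl-1,3-dioxolane | CC1(C)OC[C@@H](O1)/C(C)=C\C/C=C(C)\[C@@H](O[Si](C)(C)C(C)(C)C)CC=C(C)C | intermediate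
13 | (2S,3Z,6Z,8S)-8-(tert-butyldimethylsilyloxy)-3,7,11-trimethyldodeca-3,6,10-triene-1,2-diol | OC[C@@H](O)/C(C)=C\C/C=C(C)\[C@@H](O[Si](C)(C)C(C)(C)C)CC=C(C)C | intermediate
14 | (2S,3Z,6Z,8S)-8-(tert-butyldimethylsilyloxy)-3,7,11-trimethyl-1,2-bis(triethylsilyloxy)dodeca-3,6,10-triene | CC[Si](CC)(CC)OC[C@@H](O[Si](CC)(CC)CC)/C(C)=C\C/C=C(C)\[C@@H](O[Si](C)(C)C(C)(C)C)CC=C(C)C | intermediate
15 | (2S,3Z,6Z,8S)-8-(tert-butyldimethylsilyloxy)-3,7,11-trimethyl-2-(triethylsilyloxy)dodeca-3,6,10-trienal | O=C[C@@H](O[Si](CC)(CC)CC)/C(C)=C\C/C=C(C)\[C@@H](O[Si](C)(C)C(C)(C)C)CC=C(C)C | intermediate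
16 | (1S,2S,6S)-6-[(3S)-3-(tert-butyldimethylsilyloxy)-6-methylhepta-1,5-dien-2-yl]-3-methyl-2-(triethylsilyloxy)cyclohex-3-en-1-ol | C=C([C@H](CC=C(C)C)O[Si](C)(C)C(C)(C)C)[C@@H]1CC=C(C)[C@H](O[Si](CC)(CC)CC)[C@H]1O | intermediate
17 | (2S,6S)-6-[(3S)-3-(tert-butyldimethylsilyloxy)-6-methylhepta-1,5-dien-2-yl]-3-methyl-2-(triethylsilyloxy)cyclohex-3-en-1-one | C=C([C@H](CC=C(C)C)O[Si](C)(C)C(C)(C)C)[C@@H]1CC=C(C)[C@H](O[Si](CC)(CC)CC)C1=O | intermediate
18 | (1R,2S,6S)-6-[(3S)-3-(tert-butyldimethylsilyloxy)-6-methylhepta-1,5-dien-2-yl]-3-methyl-2-(triethylsilyloxy)cyclohex-3-en-1-ol | C=C([C@H](CC=C(C)C)O[Si](C)(C)C(C)(C)C)[C@@H]1CC=C(C)[C@H](O[Si](CC)(CC)CC)[C@@H]1O | intermediate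
19 | (1R,2S,6S)-6-[(3S)-3-(tert-butyldimethylsilyloxy)-6-methylhepta-1,5-dien-2-yl]-3-methylcyclohex-3-ene-1,2-diol | C=C([C@H](CC=C(C)C)O[Si](C)(C)C(C)(C)C)[C@@H]1CC=C(C)[C@H](O)[C@@H]1O | intermediate
20 | (1R,2R,3R,4S,6S)-4-[(3S)-3-(tert-butyldimethylsilyloxy)-6-methylhepta-1,5-dien-2-yl]-1-methyl-7-oxabicyclo[4.1.0]heptane-2,3-diol | C=C([C@H](CC=C(C)C)O[Si](C)(C)C(C)(C)C)[C@@H]1C[C@@H]2O[C@]2(C)[C@H](O)[C@@H]1O | intermediate
21 | (1S,2R,3R,4S,6S)-4-[(3S)-3-(tert-butyldimethylsilyloxy)-6-methylhepta-1,5-dien-2-yl]-1-methyl-7-oxabicyclo[4.1.0]heptane-2,3-diyl bis[(2Z)-2-methylbut-2-enoate] | C=C([C@H](CC=C(C)C)O[Si](C)(C)C(C)(C)C)[C@@H]1C[C@@H]2O[C@]2(C)[C@H](OC(=O)/C(C)=C\C)[C@@H]1OC(=O)/C(C)=C\C | intermediate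
22 | (1S,2R,3R,4S,6S)-4-[(3S)-3-hydroxy-6-methylhepta-1,5-dien-2-yl]-1-methyl-7-oxabicyclo[4.1.0]heptane-2,3-diyl bis[(2Z)-2-methylbut-2-enoate] | C=C([C@H](CC=C(C)C)O)[C@@H]1C[C@@H]2O[C@]2(C)[C@H](OC(=O)/C(C)=C\C)[C@@H]1OC(=O)/C(C)=C\C | intermediate
23 | (1S,2R,3R,4S,6S)-4-[(3S)-3-acetoxy-6-methylhepta-1,5-dien-2-yl]-1-methyl-7-oxabicyclo[4.1.0]heptane-2,3-diyl bis[(2Z)-2-methylbut-2-enoate] | C=C([C@H](CC=C(C)C)OC(C)=O)[C@@H]1C[C@@H]2O[C@]2(C)[C@H](OC(=O)/C(C)=C\C)[C@@H]1OC(=O)/C(C)=C\C | target

**Step count**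

Total: 17 steps. Longest linear sequence: 15 steps (5 → 23, steps 3–17); the branch from 1 (steps 1–2) joins at step 6.

**Steps most likely to fail**

Step 10 (key ene closure). What may go wrong: erosion of the stereochemical relay from C2 to C6 (competition of a chair with pseudoaxial silyloxy group, or a mismatched influence of the C8 centre), cationic leakage (1,2-hydride shift from C8, proton loss toward C8), and epimerisation or alkene migration in the sensitive aldehyde before it cyclises. Fallback: give up substrate control by a stoichiometric aluminium Lewis acid and close the same bond under catalyst control with a confined chiral Brønsted acid of the imidodiphosphorimidate class (a few mol%, non-polar solvent, low temperature). Acids of this class are known to catalyse carbonyl-ene cyclisations of olefinic terpenoid aldehydes through a concerted, pocket-bound transition state, so the acid enantiomer (both would be screened for the matched case) rather than the acyclic C2 relay would fix C6, and free cations would be avoided. The fallback sets out from 15 and comes back at 16; any 18 formed alongside would also be oxidised to 17 in step 11. No new compound arises.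

Step 5 (mono-olefination of the bis-phosphonium salt). What may go wrong: ylide exchange between the mono-ylide and the product salt leading to double olefination, incomplete Z-selectivity, and base-induced epimerisation or β-elimination of the α-alkoxy ketone. Fallback: build the C4–C6 unit stepwise from a protected hydroxypropyl ylide; it sets out from 7 and comes back at 12. Wittig olefination of 7 with the ylide of commercial [3-(tert-butyldimethylsilyloxy)propyl]triphenylphosphonium bromide (KN(SiMe3)2, THF, −78 °C → rt) would give (4S)-4-[(2Z)-5-(tert-butyldimethylsilyloxy)pent-2-en-2-yl]-2,2-dimethyl-1,3-dioxolane F1. Bu4NF in THF would give (3Z)-4-[(4S)-2,2-dimethyl-1,3-dioxolan-4-yl]pent-3-en-1-ol F2. I2, PPh3 and imidazole would give (4S)-4-[(2Z)-5-iodopent-2-en-2-yl]-2,2-dimethyl-1,3-dioxolane F3. PPh3 in MeCN at 80 °C would give {(3Z)-4-[(4S)-2,2-dimethyl-1,3-dioxolan-4-yl]pent-3-en-1-yl}triphenylphosphonium iodide F4, which takes the place of 10 in step 6 and leads to 12.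

Step 15 (double angeloylation). What may go wrong: incomplete second acylation of the hindered cis-diol, Z-to-E isomerisation of the angelate under basic conditions, and base- or nucleophile-induced opening of the oxirane. Fallback: esterify one hydroxyl at a time and place the first ester before the epoxide exists; it sets out from 18 and comes back at 21. Acylation of the free C1 hydroxyl of 18 (angelic anhydride, LiN(SiMe3)2, THF, −40 °C) would give (1R,2S,6S)-6-[(3S)-3-(tert-butyldimethylsilyloxy)-6-methylhepta-1,5-dien-2-yl]-3-methyl-2-(triethylsilyloxy)cyclohex-3-en-1-yl (2Z)-2-methylbut-2-enoate F5. PPTS in MeOH would give (1R,2S,6S)-6-[(3S)-3-(tert-butyldimethylsilyloxy)-6-methylhepta-1,5-dien-2-yl]-2-hydroxy-3-methylcyclohex-3-en-1-yl (2Z)-2-methylbut-2-enoate F6. VO(acac)2 and t-BuOOH, directed by the allylic C2 hydroxyl, would give (1R,2R,3R,4S,6S)-4-[(3S)-3-(tert-butyldimethylsilyloxy)-6-methylhepta-1,5-dien-2-yl]-2-hydroxy-1-methyl-7-oxabicyclo[4.1.0]heptan-3-yl (2Z)-2-methylbut-2-enoate F7. A Yamaguchi-type esterification of F7 (mixed anhydride of angelic acid and 2,4,6-trichlorobenzoyl chloride, Et3N, toluene) would give 21. A silyl shift in step 12 would not matter, since both oxygens end as angelates.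

**Further compounds**

F0 | step 10 | none | none
F1 | step 5 | (4S)-4-[(2Z)-5-(tert-butyldimethylsilyloxy)pent-2-en-2-yl]-2,2-dimethyl-1,3-dioxolane | CC1(C)OC[C@@H](O1)/C(C)=C\CCO[Si](C)(C)C(C)(C)C
F2 | step 5 | (3Z)-4-[(4S)-2,2-dimethyl-1,3-dioxolan-4-yl]pent-3-en-1-ol | CC1(C)OC[C@@H](O1)/C(C)=C\CCO
F3 | step 5 | (4S)-4-[(2Z)-5-iodopent-2-en-2-yl]-2,2-dimethyl-1,3-dioxolane | CC1(C)OC[C@@H](O1)/C(C)=C\CCI
F4 | step 5 | {(3Z)-4-[(4S)-2,2-dimethyl-1,3-dioxolan-4-yl]pent-3-en-1-yl}triphenylphosphonium iodide | CC1(C)OC[C@@H](O1)/C(C)=C\CC[P+](c1ccccc1)(c1ccccc1)c1ccccc1.[I-]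
F5 | step 15 | (1R,2S,6S)-6-[(3S)-3-(tert-butyldimethylsilyloxy)-6-methylhepta-1,5-dien-2-yl]-3-methyl-2-(triethylsilyloxy)cyclohex-3-en-1-yl (2Z)-2-methylbut-2-enoate | C=C([C@H](CC=C(C)C)O[Si](C)(C)C(C)(C)C)[C@@H]1CC=C(C)[C@H](O[Si](CC)(CC)CC)[C@@H]1OC(=O)/C(C)=C\C
F6 | step 15 | (1R,2S,6S)-6-[(3S)-3-(tert-butyldimethylsilyloxy)-6-methylhepta-1,5-dien-2-yl]-2-hydroxy-3-methylcyclohex-3-en-1-yl (2Z)-2-methylbut-2-enoate | C=C([C@H](CC=C(C)C)O[Si](C)(C)C(C)(C)C)[C@@H]1CC=C(C)[C@H](O)[C@@H]1OC(=O)/C(C)=C\C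
F7 | step 15 | (1R,2R,3R,4S,6S)-4-[(3S)-3-(tert-butyldimethylsilyloxy)-6-methylhepta-1,5-dien-2-yl]-2-hydroxy-1-methyl-7-oxabicyclo[4.1.0]heptan-3-yl (2Z)-2-methylbut-2-enoate | C=C([C@H](CC=C(C)C)O[Si](C)(C)C(C)(C)C)[C@@H]1C[C@@H]2O[C@]2(C)[C@H](O)[C@@H]1OC(=O)/C(C)=C\C
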